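Labdane numbering is used. Ring A (C1–C5, C10) is cut at C3–C4 and C1–C2, which frees C2–C3 as a two-carbon insert between the gem-dimethyl carbon C4 and the C1 methylene on quaternary C10. Both flanks are neopentyl, so C4 is made as a tertiary radical and C1 as an aldehyde. The precursor is monocyclic: an (R)-carvone whose isopropenyl group is latent C4 and whose new C10 carries CH3 and CHO. Iron-hydride hydrogen-atom transfer, Giese addition to methyl vinyl ketone and aldol closure build ring A in one operation. The acetyl group later becomes the 2α-acetate by Baeyer–Villiger oxidation. Ring B oxygenation and the side chain follow.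

Key step: step 4

Remark: α/β refer to the usual labdane drawing (C10–CH3 β, H5 α). "Decalin core" means the 4,4,8,10-tetramethyl-trans-decalin in labdane numbering. Compound 19 is taken as commercially available.

Step 1
Reactants: 1 (R)-(−)-carvone
Product: 3 (5R,6S)-6-methylcarvone, via lithium dienolate 2 (not isolated)
Conditions: LDA, THF, −78 °C; MeI, −78 → 0 °C
Reagents that add atoms: methyl iodide CI
Why: Kinetic α′-deprotonation of the enone and SN2 enolate alkylation anti to the isopropenyl group should give the trans product, whose new centre is flattened again in step 2 and is therefore of no consequence.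

Step 2
Reactants: 3 (5R,6S)-6-methylcarvone
Product: 5 (5S,6R)-6-(hydroxymethyl)-6-methylcarvone, via lithium dienolate 4 (not isolated)
Conditions: LDA, THF, −78 → 0 °C; monomeric CH2O in THF, −78 °C
Reagents that add atoms: formaldehyde C=O
Why: Aldol addition of the tetrasubstituted enolate to formaldehyde should occur anti to the neighbouring pseudoaxial isopropenyl group, which sets quaternary C10 with CH2OH (future C1) trans and CH3 cis to the C5 substituent.

Step 3
Reactants: 5 (5S,6R)-6-(hydroxymethyl)-6-methylcarvone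
Product: 6 (5S,6R)-6-formyl-6-methylcarvone
Conditions: Dess–Martin periodinane, CH2Cl2, 0 °C → rt; used without chromatography
Reagents that add atoms: none
Why: Dess–Martin oxidation is neutral and base-free, so retro-aldol loss of formaldehyde from 5 and deformylation of the non-enolisable β-keto aldehyde should be avoided.

Step 4
Reactants: 6 (5S,6R)-6-formyl-6-methylcarvone; 7 methyl vinyl ketone
Product: 8 2α-acetyl-1β-hydroxy-7-en-9-one of the decalin core
Conditions: Fe(acac)3 (cat.), PhSiH2(Oi-Pr), 7 (excess), THF, 0 °C → rt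
Reagents that add atoms: none
Why: An iron hydride formed from Fe(acac)3 and the silane transfers H• to the CH2 terminus of the isopropenyl group (MHAT), the tertiary C4 radical adds to the CH2 terminus of 7 (Giese addition, C3–C4), Fe(II) reduces the α-keto radical to an iron enolate, and this enolate adds through C2 to the formyl carbon on C10 (aldol, C1–C2). The closest known reaction type is the HAT-initiated radical–polar crossover annulation of an alkene-bearing aldehyde with an enone or enal. Ring A closes in a 6-(enolexo)-exo-trig aldol through a chair built on the trans-diequatorial C5 and C10 arms, so the preset C5 and C10 centres dictate the trans ring fusion. At C2 the acyl group should take the equatorial α position because the β-axial site is blocked by the axial C4 and C10 methyl groups, and C1 is expected to carry an equatorial β-OH, but neither centre is critical since C1 is flattened in step 5 and C2 is equilibrated in step 6 (stereoconvergent). The step needs chemoselective HAT to the electron-rich 1,1-disubstituted alkene over the conjugated trisubstituted C7=C8 bond and over 7, which the intrinsically faster HAT to terminal disubstituted alkenes and the excess of 7 should secure. The C4 radical has no intramolecular acceptor in reach (only four-membered closures), and the enolate should prefer the aldehyde to the hindered conjugated C9 ketone, whose attack would give a bridged bicyclo[3.3.1] system.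

Step 5
Reactants: 8 2α-acetyl-1β-hydroxy-7-en-9-one of the decalin core
Product: 10 2-acetyl-1,7-dien-9-one of the decalin core, via mesylate 9 (not isolated)
Conditions: MsCl, Et3N, CH2Cl2, 0 °C; then DBU, rt
Reagents that add atoms: none
Why: Mesylation through sulfene tolerates the neopentyl alcohol, and DBU-induced E1cB elimination across C1–C2 should give the same acetylcyclohexene from either C1 epimer.

Step 6
Reactants: 10 2-acetyl-1,7-dien-9-one of the decalin core
Product: 13 2α-acetyl-7-en-9-one of the decalin core, via boron enolate 11 (not isolated), via axial 2β-epimer 12 (not isolated)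
Conditions: catecholborane, THF, 0 °C → rt; then H2O/MeOH, K2CO3 (cat.), rt
Reagents that add atoms: none
Why: Uncatalysed conjugate reduction with catecholborane runs through a six-membered cyclic transition state open only to s-cis enones, so the acetyl enone should be reduced and the s-trans-locked ring B enone spared, and base equilibration then places the acetyl group equatorial (2α), away from the two axial β-methyl groups.

Step 7
Reactants: 13 2α-acetyl-7-en-9-one of the decalin core
Product: 14 2α-acetoxy-7-en-9-one of the decalin core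
Conditions: mCPBA, CH2Cl2, rt
Reagents that add atoms: mCPBA OOC(=O)c1cccc(Cl)c1
Why: Baeyer–Villiger oxidation with migration of the secondary C2 carbon under retention should give the 2α-acetate, while the electron-poor enone alkene and the hindered conjugated C9 ketone react far more slowly.

Step 8
Reactants: 14 2α-acetoxy-7-en-9-one of the decalin core
Product: 15 2α-acetoxy-7-ene-6,9-dione of the decalin core
Conditions: Pd(OH)2/C (cat.), t-BuOOH, K2CO3 (cat.), CH2Cl2, 4 °C → rt
Reagents that add atoms: tert-butyl hydroperoxide CC(C)(C)OO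
Why: Allylic oxidation of an enone to a 1,4-enedione by tert-butylperoxy radicals should attack C6, the only CH2 whose radical is conjugated through C7=C8 with the carbonyl, and the trans ring fusion is the thermodynamic one so C5 is not endangered.

Step 9
Reactants: 15 2α-acetoxy-7-ene-6,9-dione of the decalin core
Product: 17 2α,6β-dihydroxy-7-en-9-one of the decalin core, via hydroxy acetate 16 (not isolated)
Conditions: NaBH4, CeCl3·7H2O, MeOH, −78 °C; acetone quench; then K2CO3 (cat.), MeOH, 0 °C → rt
Reagents that add atoms: none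
Why: Luche 1,2-reduction should select C6=O because C9=O is flanked by quaternary C10 and methyl-bearing C8 (the bias known from 4-oxoisophorone), hydride arrives from the open α face opposite to the axial C4 and C10 methyl groups to set 6β-OH, and carbonate-catalysed methanolysis frees the 2α-OH ahead of the organolithium step.

Step 10
Reactants: 17 2α,6β-dihydroxy-7-en-9-one of the decalin core
Product: 18 2α,6β-bis(triethylsilyloxy)-7-en-9-one of the decalin core
Conditions: TESOTf, 2,6-lutidine, CH2Cl2, −78 → 0 °C
Reagents that add atoms: triethylsilyl triflate CC[Si](CC)(CC)OS(=O)(=O)C(F)(F)F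
Why: Silylation with a silyl triflate and a hindered pyridine base should also reach the axial, doubly 1,3-diaxially flanked 6β-OH and shields both alcohols from the organolithium reagent.

Step 11
Reactants: 19 4-(tert-butyldimethylsilyloxy)but-1-yne
Product: 22 (E)-5-(tert-butyldimethylsilyloxy)-3-methylpent-2-en-1-ol, via alkenylalane 20 (not isolated), via lithium alanate 21 (not isolated)
Conditions: Me3Al, Cp2ZrCl2 (cat.), CH2Cl2, 0 °C → rt; n-BuLi, THF, −78 °C; (CH2O)n, rt
Reagents that add atoms: trimethylaluminium C[Al](C)C; formaldehyde (from paraformaldehyde) C=O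
Why: Negishi zirconium-catalysed carboalumination adds CH3 and Al syn across the terminal alkyne with Al at the terminus, and hydroxymethylation of the alanate with retention fixes the (E)-trisubstituted C13=C14 alkene.

Step 12
Reactants: 22 (E)-5-(tert-butyldimethylsilyloxy)-3-methylpent-2-en-1-ol
Product: 23 (E)-1-(tert-butyldiphenylsilyloxy)-5-(tert-butyldimethylsilyloxy)-3-methylpent-2-ene
Conditions: TBDPSCl, imidazole, CH2Cl2, rt
Reagents that add atoms: tert-butyldiphenylsilyl chloride CC(C)(C)[Si](Cl)(c1ccccc1)c1ccccc1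
Why: Standard imidazole-promoted silylation installs the acid-stable TBDPS group, chosen to survive steps 13 and 16.

Step 13
Reactants: 23 (E)-1-(tert-butyldiphenylsilyloxy)-5-(tert-butyldimethylsilyloxy)-3-methylpent-2-ene
Product: 24 (E)-5-(tert-butyldiphenylsilyloxy)-3-methylpent-3-en-1-ol
Conditions: CSA (cat.), MeOH/CH2Cl2, 0 °C
Reagents that add atoms: none
Why: Acid-catalysed methanolysis should remove the primary TBS ether much faster than the bulkier TBDPS ether (selective silyl ether cleavage).

Step 14
Reactants: 24 (E)-5-(tert-butyldiphenylsilyloxy)-3-methylpent-3-en-1-ol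
Product: 25 (E)-tert-butyl[(5-iodo-3-methylpent-2-en-1-yl)oxy]diphenylsilane
Conditions: I2, PPh3, imidazole, CH2Cl2, 0 °C
Reagents that add atoms: iodine II
Why: Appel-type iodination (SN2 on the alkoxyphosphonium ion) of the unhindered primary alcohol leaves the alkene geometry untouched.

Step 15
Reactants: 25 (E)-tert-butyl[(5-iodo-3-methylpent-2-en-1-yl)oxy]diphenylsilane; 18 2α,6β-bis(triethylsilyloxy)-7-en-9-one of the decalin core
Product: 27 15-(tert-butyldiphenylsilyloxy)-2α,6β-bis(triethylsilyloxy)labda-7,13E-dien-9β-ol, via alkyllithium 26 (not isolated)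
Conditions: 25, t-BuLi (2 equiv per 25), Et2O/pentane, −78 °C; then 18, −78 → −20 °C
Reagents that add atoms: none
Why: Lithium–iodine exchange followed by 1,2-addition of the primary alkyllithium to the α-blocked enone carbonyl should occur from the α face opposite to the axial C10 methyl group, and the C9 configuration is lost again in step 16.

Step 16
Reactants: 27 15-(tert-butyldiphenylsilyloxy)-2α,6β-bis(triethylsilyloxy)labda-7,13E-dien-9β-ol
Product: 29 7α-acetoxy-15-(tert-butyldiphenylsilyloxy)labda-8,13E-diene-2α,6β-diol, via bis-TES 7α-acetate 28 (not isolated)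
Conditions: AcOH, TsOH·H2O (cat.), CH2Cl2, −20 → 0 °C; then AcOH/THF/H2O, rt
Reagents that add atoms: acetic acid CC(=O)O
Why: In this acid-catalysed allylic (SN1′) transposition the strained tertiary C9 alcohol should ionise to the C7–C8–C9 allyl cation, acetic acid captures it at the less hindered C7 terminus by axial attack on the α face anti to the bulky 6β-silyloxy group (setting 7α-OAc and the tetrasubstituted C8=C9 alkene), and aqueous acetic acid then cleaves both TES ethers but not the TBDPS ether.

Step 17
Reactants: 29 7α-acetoxy-15-(tert-butyldiphenylsilyloxy)labda-8,13E-diene-2α,6β-diol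
Product: 30 2α,7α-diacetoxy-15-(tert-butyldiphenylsilyloxy)labda-8,13E-dien-6β-ol
Conditions: Ac2O, pyridine, DMAP (cat.), CH2Cl2, 0 °C
Reagents that add atoms: acetic anhydride CC(=O)OC(C)=O
Why: Sterically differentiated acylation should acetylate only the equatorial 2α-OH, since the axial 6β-OH lies between two syn-axial methyl groups, and the trans-diaxial 6,7-arrangement rules out acetyl migration.

Step 18
Reactants: 30 2α,7α-diacetoxy-15-(tert-butyldiphenylsilyloxy)labda-8,13E-dien-6β-ol
Product: 31 2α,7α-diacetoxy-6β-(3-methylbutanoyloxy)-15-(tert-butyldiphenylsilyloxy)labda-8,13E-diene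
Conditions: isovaleric anhydride, DMAP, Et3N, 1,2-dichloroethane, 60 °C
Reagents that add atoms: isovaleric anhydride CC(C)CC(=O)OC(=O)CC(C)C
Why: DMAP-mediated acyl transfer under forcing conditions should esterify the last free, hindered 6β-OH.

Step 19
Reactants: 31 2α,7α-diacetoxy-6β-(3-methylbutanoyloxy)-15-(tert-butyldiphenylsilyloxy)labda-8,13E-diene
Product: 32 2α,7α-diacetoxy-6β-(3-methylbutanoyloxy)labda-8,13E-dien-15-ol (target)
Conditions: HF·pyridine, pyridine/THF, 0 °C → rt
Reagents that add atoms: none
Why: Fluoride-induced Si–O cleavage under mildly acidic buffered conditions should leave the three esters, including the allylic acetate, untouched.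

Compound list
1 | (R)-(−)-carvone | C=C(C)[C@@H]1CC=C(C)C(=O)C1 | starting material
2 | lithium cross-conjugated dienolate of 1 | C=C(C)[C@@H]1CC=C(C)C(O[Li])=C1 | intermediate
3 | (5R,6S)-6-methylcarvone (CH3 trans to isopropenyl) | C=C(C)[C@@H]1CC=C(C)C(=O)[C@H]1C | intermediate
4 | lithium dienolate of 3 | C=C(C)[C@@H]1CC=C(C)C(O[Li])=C1C | intermediate
5 | (5S,6R)-6-(hydroxymethyl)-6-methylcarvone (CH2OH trans, CH3 cis to isopropenyl) | C=C(C)[C@@H]1CC=C(C)C(=O)[C@@]1(C)CO | intermediate
6 | (5S,6R)-6-formyl-6-methylcarvone | C=C(C)[C@@H]1CC=C(C)C(=O)[C@@]1(C)C=O | intermediate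
7 | methyl vinyl ketone | C=CC(C)=O | starting material
8 | 2α-acetyl-1β-hydroxy-7-en-9-one of the decalin core | CC(=O)[C@H]1CC(C)(C)[C@@H]2CC=C(C)C(=O)[C@@]2(C)[C@@H]1O | intermediate
9 | 1β-mesylate of 8 | CC(=O)[C@H]1CC(C)(C)[C@@H]2CC=C(C)C(=O)[C@@]2(C)[C@@H]1OS(C)(=O)=O | intermediate
10 | 2-acetyl-1,7-dien-9-one of the decalin core | CC(=O)C1=C[C@]2(C)C(=O)C(C)=CC[C@H]2C(C)(C)C1 | intermediate
11 | catecholboron enolate from 10 (O cis to C1) | C/C(OB3Oc4ccccc4O3)=C1\CC(C)(C)[C@@H]2CC=C(C)C(=O)[C@@]2(C)C1 | intermediate
12 | 2β-acetyl (axial) epimer of 13 | CC(=O)[C@@H]1CC(C)(C)[C@@H]2CC=C(C)C(=O)[C@@]2(C)C1 | intermediate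
13 | 2α-acetyl-7-en-9-one of the decalin core | CC(=O)[C@H]1CC(C)(C)[C@@H]2CC=C(C)C(=O)[C@@]2(C)C1 | intermediate
14 | 2α-acetoxy-7-en-9-one of the decalin core | CC(=O)O[C@H]1CC(C)(C)[C@@H]2CC=C(C)C(=O)[C@@]2(C)C1 | intermediate
15 | 2α-acetoxy-7-ene-6,9-dione of the decalin core | CC(=O)O[C@H]1CC(C)(C)[C@@H]2C(=O)C=C(C)C(=O)[C@@]2(C)C1 | intermediate
16 | 2α-acetoxy-6β-hydroxy-7-en-9-one of the decalin core | CC(=O)O[C@H]1CC(C)(C)[C@@H]2[C@H](O)C=C(C)C(=O)[C@@]2(C)C1 | intermediate
17 | 2α,6β-dihydroxy-7-en-9-one of the decalin core | O[C@H]1CC(C)(C)[C@@H]2[C@H](O)C=C(C)C(=O)[C@@]2(C)C1 | intermediate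
18 | 2α,6β-bis(triethylsilyloxy)-7-en-9-one of the decalin core | CC[Si](CC)(CC)O[C@H]1CC(C)(C)[C@@H]2[C@H](O[Si](CC)(CC)CC)C=C(C)C(=O)[C@@]2(C)C1 | intermediate
19 | 4-(tert-butyldimethylsilyloxy)but-1-yne | C#CCCO[Si](C)(C)C(C)(C)C | starting material
20 | (E)-alkenyl(dimethyl)alane from 19 | C[Al](C)/C=C(\C)CCO[Si](C)(C)C(C)(C)C | intermediate
21 | lithium butyl(dimethyl)alkenylalanate | [Li+].CCCC[Al-](C)(C)/C=C(\C)CCO[Si](C)(C)C(C)(C)C | intermediate
22 | (E)-5-(tert-butyldimethylsilyloxy)-3-methylpent-2-en-1-ol | CC(C)(C)[Si](C)(C)OCC/C(C)=C/CO | intermediate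
23 | (E)-1-(tert-butyldiphenylsilyloxy)-5-(tert-butyldimethylsilyloxy)-3-methylpent-2-ene | CC(C)(C)[Si](C)(C)OCC/C(C)=C/CO[Si](c1ccccc1)(c1ccccc1)C(C)(C)C | intermediate
24 | (E)-5-(tert-butyldiphenylsilyloxy)-3-methylpent-3-en-1-ol | OCC/C(C)=C/CO[Si](c1ccccc1)(c1ccccc1)C(C)(C)C | intermediate
25 | (E)-tert-butyl[(5-iodo-3-methylpent-2-en-1-yl)oxy]diphenylsilane | ICC/C(C)=C/CO[Si](c1ccccc1)(c1ccccc1)C(C)(C)C | intermediate
26 | alkyllithium from 25 | [Li]CC/C(C)=C/CO[Si](c1ccccc1)(c1ccccc1)C(C)(C)C | intermediate
27 | 15-(tert-butyldiphenylsilyloxy)-2α,6β-bis(triethylsilyloxy)labda-7,13E-dien-9β-ol | CC[Si](CC)(CC)O[C@H]1CC(C)(C)[C@@H]2[C@H](O[Si](CC)(CC)CC)C=C(C)[C@@](O)(CC/C(C)=C/CO[Si](c3ccccc3)(c3ccccc3)C(C)(C)C)[C@@]2(C)C1 | intermediate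
28 | 7α-acetoxy-15-(tert-butyldiphenylsilyloxy)-2α,6β-bis(triethylsilyloxy)labda-8,13E-diene | CC[Si](CC)(CC)O[C@H]1CC(C)(C)[C@@H]2[C@H](O[Si](CC)(CC)CC)[C@@H](OC(C)=O)C(C)=C(CC/C(C)=C/CO[Si](c3ccccc3)(c3ccccc3)C(C)(C)C)[C@@]2(C)C1 | intermediate
29 | 7α-acetoxy-15-(tert-butyldiphenylsilyloxy)labda-8,13E-diene-2α,6β-diol | O[C@H]1CC(C)(C)[C@@H]2[C@H](O)[C@@H](OC(C)=O)C(C)=C(CC/C(C)=C/CO[Si](c3ccccc3)(c3ccccc3)C(C)(C)C)[C@@]2(C)C1 | intermediate
30 | 2α,7α-diacetoxy-15-(tert-butyldiphenylsilyloxy)labda-8,13E-dien-6β-ol | CC(=O)O[C@H]1CC(C)(C)[C@@H]2[C@H](O)[C@@H](OC(C)=O)C(C)=C(CC/C(C)=C/CO[Si](c3ccccc3)(c3ccccc3)C(C)(C)C)[C@@]2(C)C1 | intermediate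
31 | 2α,7α-diacetoxy-6β-(3-methylbutanoyloxy)-15-(tert-butyldiphenylsilyloxy)labda-8,13E-diene | CC(=O)O[C@H]1CC(C)(C)[C@@H]2[C@H](OC(=O)CC(C)C)[C@@H](OC(C)=O)C(C)=C(CC/C(C)=C/CO[Si](c3ccccc3)(c3ccccc3)C(C)(C)C)[C@@]2(C)C1 | intermediate
32 | 2α,7α-diacetoxy-6β-(3-methylbutanoyloxy)labda-8,13E-dien-15-ol (CNP0257091.1) | CC(=O)O[C@H]1CC(C)(C)[C@@H]2[C@H](OC(=O)CC(C)C)[C@@H](OC(C)=O)C(C)=C(CC/C(C)=C/CO)[C@@]2(C)C1 | target

Total step count: 19. Longest linear sequence: 15 steps (steps 1–10 and 15–19). Steps 11–14 form the side-chain branch.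

Steps most likely to fail

Step 4. The formyl group may be lost by retro-Claisen cleavage in the reaction medium. Hydrogen-atom transfer may go to the wrong alkene, the acceptor may oligomerise, or the enolate may be protonated before ring closure.
Fallback (radical from a halide, closure through a boron enolate), setting out from 6:
- Markovnikov hydroiodination of the isopropenyl group (TMSCl, NaI, H2O, MeCN) gives the tertiary iodide F1.
- Treatment with Et3B/air and 7 in CH2Cl2 lets an ethyl radical abstract iodine.
- The C4 radical adds to 7, and Et3B traps the α-keto radical as a boron enolate, which closes on the formyl group.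
- Both ring A bonds are still formed in one operation, and the sequence comes back to the route at 8.

Step 16. The allylic C6–O bond may ionise in competition. The allyl cation may lose a proton to give dienes. Facial selectivity at C7 may be poor.
Fallback (oxidation, reduction and inversion in place of cation capture), setting out from 27:
- Babler–Dauben oxidative transposition with PCC gives the 6β-silyloxy-8-en-7-one F2.
- Luche reduction from the α face gives the 7β-alcohol F3.
- Mitsunobu inversion with acetic acid (PPh3, DIAD) comes back to the route at 28, which is desilylated to 29 as in step 16.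

Step 9. Discrimination between the two enedione carbonyl groups may be poor, and over-reduction or 1,4-reduction may intervene.
Fallback (exhaustive reduction, then stereoelectronically selective re-oxidation), setting out from 15:
- Excess NaBH4/CeCl3 at 0 °C reduces both carbonyl groups from the α face to the 6β,9β-enediol F4.
- MnO2 then oxidises only the pseudoequatorial 9β-alcohol, whose axial C–H bond overlaps with the alkene. The axial 6β-alcohol is spared.
- The sequence comes back to the route at 16, which is methanolysed to 17 as in step 9.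

Further compounds
F1 | step 4 | (5R,6R)-6-formyl-5-(2-iodopropan-2-yl)-2,6-dimethylcyclohex-2-en-1-one | CC(C)(I)[C@@H]1CC=C(C)C(=O)[C@@]1(C)C=O
F2 | step 16 | 15-(tert-butyldiphenylsilyloxy)-2α,6β-bis(triethylsilyloxy)labda-8,13E-dien-7-one | CC[Si](CC)(CC)O[C@H]1CC(C)(C)[C@@H]2[C@H](O[Si](CC)(CC)CC)C(=O)C(C)=C(CC/C(C)=C/CO[Si](c3ccccc3)(c3ccccc3)C(C)(C)C)[C@@]2(C)C1
F3 | step 16 | 15-(tert-butyldiphenylsilyloxy)-2α,6β-bis(triethylsilyloxy)labda-8,13E-dien-7β-ol | CC[Si](CC)(CC)O[C@H]1CC(C)(C)[C@@H]2[C@H](O[Si](CC)(CC)CC)[C@H](O)C(C)=C(CC/C(C)=C/CO[Si](c3ccccc3)(c3ccccc3)C(C)(C)C)[C@@]2(C)C1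
F4 | step 9 | 2α-acetoxy-7-ene-6β,9β-diol of the decalin core | CC(=O)O[C@H]1CC(C)(C)[C@@H]2[C@H](O)C=C(C)[C@H](O)[C@@]2(C)C1
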